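The data were computed for an exercise; scatter was added.

At early times the north run filled with intermediate ahead of product, reading 7.4% against 1.3% at 0.625 d.

| flask | starting material | coupling partner | free catalyst | second catalyst | remark | time |
|---|---|---|---|---|---|---|
| north | 1.3 M (fed, over 40 h) | 0.65 M | 110 mM | 1.6 mM | run made earlier; the fed solution adds 0.20 times the starting volume |  |
| east | 1.3 M (fed, over 40 h) | 0.98 M | 110 mM | 1.6 mM | run made earlier; the fed solution adds 0.20 times the starting volume |  |
| flask | 1.3 M (fed, over 40 h) | 1.30 M | 110 mM | 1.6 mM | the fed solution adds 0.20 times the starting volume | 15 d |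

- north (time / d: intermediate / %, product / %): 0.625: 7.4, 1.3; 0.833: 13.5, 3.2; 1.25: 21.8, 7.1; 2.50: 39.9, 20.4; 4.00: 37.8, 28.8; 6.00: 37.8, 32.1; 10.0: 35.5, 33.4
- east (time / d: intermediate / %, product / %): 0.625: 7.9, 2.3; 0.833: 13.6, 3.3; 1.25: 21.8, 8.2; 2.50: 32.9, 25.6; 4.00: 32.0, 38.2; 6.00: 30.1, 42.8; 10.0: 31.1, 45.4

(standard deviation of a reading: 1 percentage point)

- amounts are per litre of the starting volume; all of the dose is in the solution fed
- percentages count the whole charge, also what has not yet gone in

- time up to 15 d at which intermediate stands highest
- the amount of intermediate, in percent of the starting material charged, at that time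

Both runs levelled off late, so I read two ratios from their last readings. Intermediate over starting material averaged 1.23. The balance quotient, c(product)/(c(intermediate)·c(coupling partner)), a reaction quotient taken in the volume after the feed, read 5.23 M⁻¹ in north and 4.49 M⁻¹ in east, and I carried their mean, 4.86 M⁻¹.

Two extreme flasks could then be solved. With the coupling step shut, the first ratio put intermediate at 55.2% of the charge. With both steps balanced throughout, the two ratios and the equal charges of this flask gave 24.2%, less than the first. I placed the peak between them and nearer the lower, borrowing a rough overshoot from the north run, whose highest reading of 39.9% stood 4.4 percentage points above its last reading, though the same difference in the east run read 1.8 points; adding the north figure to the balanced value, I expected about 28.6% soon after the feed ended at 1.7 d.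

The forecast gave 29% at 2.2 d, “well above the late value”.

The flask gave 30.5% at 2.26 d.

    coupling partner + second catalyst + intermediate ⇌ second catalyst + product (K = 5.00 M⁻¹, k = 30.0 M⁻² h⁻¹)
    starting material + free catalyst ⇌ free catalyst + intermediate (K = 1.20, k = 0.520 M⁻¹ h⁻¹)

In the flask, the coupling step relaxed with a half-life of 0.775 d at the longest time, both directions counted, much shorter than the 15 d allowed. The flask ended with 56.3% product, 23.8% intermediate and 43.7% of its coupling partner left, so the balance quotient gives product over intermediate as 2.30, against 2.37 from those amounts. The neighbour charged with 0.52 M of coupling partner ended with 27.3% product, 39.7% intermediate and 31.8% of its partner left, where the quotient gives 0.670 against 0.688.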